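The data were generated by integration from invented constants, noise included.

**Feed and loss.** The stirred vessel maple takes substrate at a steady rate for 2.5 d, and its readings stop at 20.0 h. Larch ran the same feed to the end with twice the free catalyst.

the same everywhere: substrate 18 mM (fed, over 2.5 d)
- maple: capture agent 1.8 mM; free catalyst 0.32 mM; the very flask that is asked about, followed so far
- larch: capture agent 1.8 mM; free catalyst 0.64 mM; run made earlier
- flask: capture agent 1.80 mM; free catalyst 0.32 mM; time 2.5 d

maple run (percent of the substrate charged)

| time / h | substrate / % | over-reaction product / % | trapped intermediate / % | target / % | catalyst intermediate A / % | catalyst intermediate B / % |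
|---|---|---|---|---|---|---|
| 1.00 | 1.7 | 0 | 0 | 0 | 0.4 | 0 |
| 3.00 | 4.4 | 0 | 0 | 0 | 0 | 0.1 |
| 5.00 | 7.8 | 0 | 0 | 0.1 | 0.6 | 0 |
| 8.00 | 12.7 | 0 | 0 | 0.2 | 0.5 | 1.2 |
| 10.0 | 16.0 | 0.7 | 0.5 | 0 | 0.2 | 0.1 |
| 15.0 | 24.7 | 0.2 | 0 | 0.1 | 1.2 | 0 |
| 20.0 | 32.5 | 0 | 0.4 | 1.6 | 0.2 | 0 |

larch run (percent of the substrate charged)

| time / d | substrate / % | over-reaction product / % | trapped intermediate / % | target / % | catalyst intermediate A / % | catalyst intermediate B / % |
|---|---|---|---|---|---|---|
| 0.125 | 5.8 | 0 | 0.2 | 0.9 | 0.8 | 0 |
| 0.417 | 16.5 | 0 | 0.1 | 0.2 | 0.3 | 0 |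
| 0.625 | 24.8 | 0.5 | 0.5 | 0 | 0 | 0.1 |
| 1.04 | 40.7 | 0 | 0 | 1.3 | 0.4 | 0.3 |
| 1.67 | 65.4 | 0.5 | 0.7 | 1.1 | 0.3 | 0.4 |
| 2.08 | 81.7 | 0.5 | 0 | 0 | 0.1 | 0.4 |
| 2.50 | 98.2 | 0.1 | 0 | 1.1 | 0.7 | 0.8 |

(readings scatter by 0.5 percentage points)

- percentages count the whole charge, also what has not yet gone in

- the species that holds most of what was charged as substrate, at 2.5 d (trapped intermediate / catalyst intermediate B / over-reaction product / catalyst intermediate A / target / substrate)
- the largest share itself, whichever of these holds it, in percent of the substrate charged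

The consumed share is the fraction of the charge fed by a given time minus the fraction found as substrate. In maple at 20.0 h, 33.3% has been fed and 32.5% is found, so the consumed share is 0.833%.

**First round.** A consumed share growing in proportion to time reaches 2.50% at 2.5 d. That is more than the 1.80% read in larch at the same time, although larch was charged with more free catalyst, so the straight line is suspect.

**Second round.** Larch stands at 0.900% at 1.04 d. Its late consumption rate, the consumed share gained per day late in a run, is therefore 0.00616 d⁻¹, a reading that carries the scatter. Larch at 1.04 d and maple at 20.0 h differ by less than one scatter, so this reckoning lends maple the larch rate for the remaining 1.67 d. By this estimate the consumed share of maple comes to 1.86%, which puts substrate at 98.1%, far above that consumed share.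

**The forecast.** It names substrate at 98.7%, range 97.3% to 99.5%, on the ground that “Half the catalyst should therefore give no more conversion”. Its figure is higher than this reckoning's.

**The result.** The flask holds substrate at 98.1%, inside the forecast's range. Free catalyst in the flask goes from 18.3% of the catalyst charged at 1.25 d to 9.57% at 2.50 d, with spent catalyst at 86.9%. Target plus over-reaction product, which are part of the consumed share, grow in the flask over that stretch at 0.00843 d⁻¹, against the 0.00616 d⁻¹ of consumed share lent from larch. For the neighbour flask with a quarter of the free catalyst, that larch rate over the whole feed gives a consumed share of 1.54%, and target plus over-reaction product in that neighbour stand at 1.12%.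

    substrate + free catalyst ⇌ catalyst intermediate A (K = 6.40 M⁻¹, k = 0.0380 M⁻¹ s⁻¹)
    catalyst intermediate A ⇌ catalyst intermediate B (K = 4.50, k = 6.90 × 10⁻⁴ s⁻¹)
    catalyst intermediate B → free catalyst + target (k = 7.30 × 10⁻⁴ s⁻¹)
    2 free catalyst → spent catalyst (k = 0.0620 M⁻¹ s⁻¹)
    target → over-reaction product (k = 2.90 × 10⁻⁶ s⁻¹)
    capture agent + catalyst intermediate B → trapped intermediate (k = 0.00690 M⁻¹ s⁻¹)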